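**Retrosynthetic overview**

1. The angelate (C2–O) and the 3,4,5-trimethoxybenzoate (C6–O) are put on last; the C6 carbinol comes from a C6 ketone by reduction directed by the free C4–OH.
2. The strategy rests on the unit C6(=O)–C7H2–C8(CH3)=C9 of the seven-membered ring: C7 is the α-carbon of a ketone and C8 a vinylic carbon. The C7–C8 bond is therefore cut to a methyl ketone enolate and a (Z)-vinyl chloride, joined by intramolecular palladium-catalysed α-alkenylation.
3. The cyclisation substrate 19 carries C4 already as the isopropyl carbinol (TMS ether). This avoids a C4/C6 diketone and keeps the C4–OH available to steer hydride to C6.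
4. 19 comes from silyloxycyclopentenone 1. The C4 silyl ether directs dithiane conjugate addition (C5), enolate methylation anti to the C5 group sets C1, hydride sets C2, and isopropyl addition anti to the C5 group sets C4.
5. Ring order: the cyclopentane is present from compound 1; the seven-membered ring is closed in step 13.

Key step: step 13

**Conventions and assumption**

- Numbering for all compounds: cyclopentane C1 (quaternary, CH3), C2 (O), C3 (CH2), C4, C5; seven-membered ring C5–C6–C7–C8(CH3)=C9–C10–C1.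
- Faces: with the cyclopentane viewed so that C1→C2→C3→C4→C5 runs clockwise, groups toward the viewer are β and those away are α. The target is 1α-CH3, 2β-O-angeloyl, 4β-OH, 4α-isopropyl, 5α-H, 6α-O-aroyl (1R,2S,4S,5R,6R), cis-fused.
- Assumption: (Z)-1,3-dichlorobut-2-ene (4) is used as the pure Z isomer, separated from the commercial E/Z mixture if only the mixture is supplied; its olefin geometry is not touched before step 13.
- C2 is protected as a 4-methoxybenzyl (PMB) ether so that it stays distinct from the C4 silyl ether of 1 and from the later C6 hydroxyl.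

**Route**

Step 1
Reactants: 1 (S)-4-(tert-butyldimethylsilyloxy)cyclopent-2-en-1-one
Product: 2 (S)-4-(tert-butyldimethylsilyloxy)-2-iodocyclopent-2-en-1-one
Conditions: I2, pyridine/CH2Cl2, 0 °C → rt
Reagents that add atoms: iodine, II
Why: α-Iodination of an enone by conjugate addition of pyridine, iodination of the enolate and loss of pyridine (addition–elimination) should give the 2-iodoenone without touching the C4 stereocentre.

Step 2
Reactants: 2 (S)-4-(tert-butyldimethylsilyloxy)-2-iodocyclopent-2-en-1-one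
Product: 3 (S)-8-(tert-butyldimethylsilyloxy)-6-iodo-1,4-dioxaspiro[4.4]non-6-ene
Conditions: Me3SiOCH2CH2OSiMe3, Me3SiOTf (5 mol %), CH2Cl2, −78 → −20 °C
Reagents that add atoms: 1,2-bis(trimethylsilyloxy)ethane, C[Si](C)(C)OCCO[Si](C)(C)C
Why: Aprotic silyl-transfer ketalisation at low temperature should mask the carbonyl without moving the double bond or ionising the allylic silyl ether, so that the vinyl iodide can be metalated in the next step.

Step 3
Reactants: 3 (S)-8-(tert-butyldimethylsilyloxy)-6-iodo-1,4-dioxaspiro[4.4]non-6-ene; 4 (Z)-1,3-dichlorobut-2-ene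
Product: 6 (S)-8-(tert-butyldimethylsilyloxy)-6-[(Z)-3-chlorobut-2-enyl]-1,4-dioxaspiro[4.4]non-6-ene, via vinyllithium 5 (not isolated)
Conditions: t-BuLi (2.0 equiv), THF, −78 °C; then 4, DMPU, −78 → −20 °C
Reagents that add atoms: none
Why: Iodine–lithium exchange gives an α-ketovinyl anion equivalent that should displace the primary allylic chloride of 4 by SN2 alkylation (the γ-carbon is fully substituted and the vinylic C–Cl bond is inert to the organolithium at this temperature), so the Z-chloroalkene is transferred unchanged.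

Step 4
Reactants: 6 (S)-8-(tert-butyldimethylsilyloxy)-6-[(Z)-3-chlorobut-2-enyl]-1,4-dioxaspiro[4.4]non-6-ene
Product: 7 (S)-4-(tert-butyldimethylsilyloxy)-2-[(Z)-3-chlorobut-2-enyl]cyclopent-2-en-1-one
Conditions: oxalic acid, THF/H2O (4:1), rt
Reagents that add atoms: water, O
Why: Mild acid hydrolysis of the allylic ketal should return the enone, with the secondary silyl ether and the vinyl chloride stable to dilute oxalic acid.

Step 5
Reactants: 7 (S)-4-(tert-butyldimethylsilyloxy)-2-[(Z)-3-chlorobut-2-enyl]cyclopent-2-en-1-one; 8 2-methyl-1,3-dithiane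
Product: 11 1β-[(Z)-3-chlorobut-2-enyl]-1α-methyl-5β-(2-methyl-1,3-dithian-2-yl)-4α-(tert-butyldimethylsilyloxy)cyclopentan-2-one, via 2-lithio-2-methyl-1,3-dithiane 9 (not isolated), via lithium enolate 10 (not isolated)
Conditions: 8, n-BuLi, THF, −20 °C; HMPA, −78 °C; 7, −78 °C; MeI, −78 → −30 °C
Reagents that add atoms: iodomethane, CI
Why: The Corey–Seebach dithiane anion (acetyl anion equivalent) should add in the conjugate sense in the presence of HMPA, anti to the C4 silyloxy group (sets C5), and the tetrasubstituted lithium enolate should be methylated anti to the new C5 group (sets C1), so that the butenyl chain and the masked acetyl group end up cis.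

Step 6
Reactants: 11 1β-[(Z)-3-chlorobut-2-enyl]-1α-methyl-5β-(2-methyl-1,3-dithian-2-yl)-4α-(tert-butyldimethylsilyloxy)cyclopentan-2-one
Product: 12 1β-[(Z)-3-chlorobut-2-enyl]-1α-methyl-5β-(2-methyl-1,3-dithian-2-yl)-4α-(tert-butyldimethylsilyloxy)cyclopentan-2β-ol
Conditions: NaBH4, MeOH/THF, −20 → 0 °C
Reagents that add atoms: none
Why: Borohydride reduction of the 2,2-disubstituted cyclopentanone should occur from the α face, opposite the C5 dithianyl group and the butenyl chain (pseudo-axial when the dithianyl group sits pseudo-equatorial), giving the 2β-alcohol.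

Step 7
Reactants: 12 1β-[(Z)-3-chlorobut-2-enyl]-1α-methyl-5β-(2-methyl-1,3-dithian-2-yl)-4α-(tert-butyldimethylsilyloxy)cyclopentan-2β-ol
Product: 13 2β-(4-methoxybenzyl) ether of 12
Conditions: NaH, 4-MeOC6H4CH2Cl, Bu4NI (cat.), THF/DMF, 0 °C → rt
Reagents that add atoms: 4-methoxybenzyl chloride, COc1ccc(CCl)cc1
Why: Williamson etherification of the sodium alkoxide should protect C2–OH as a PMB ether; silyl migration from C4–O is not possible across the trans-1,3 relationship.

Step 8
Reactants: 13 2β-(4-methoxybenzyl) ether of 12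
Product: 14 1β-[(Z)-3-chlorobut-2-enyl]-2β-(4-methoxybenzyloxy)-1α-methyl-5β-(2-methyl-1,3-dithian-2-yl)cyclopentan-4α-ol
Conditions: Bu4NF, THF, rt
Reagents that add atoms: none
Why: Fluoride desilylation should free only the C4 hydroxyl, since the PMB ether, the dithiane and the vinyl chloride are inert to fluoride.

Step 9
Reactants: 14 1β-[(Z)-3-chlorobut-2-enyl]-2β-(4-methoxybenzyloxy)-1α-methyl-5β-(2-methyl-1,3-dithian-2-yl)cyclopentan-4α-ol
Product: 15 1β-[(Z)-3-chlorobut-2-enyl]-2β-(4-methoxybenzyloxy)-1α-methyl-5β-(2-methyl-1,3-dithian-2-yl)cyclopentan-4-one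
Conditions: Dess–Martin periodinane, pyridine, CH2Cl2, 0 °C → rt
Reagents that add atoms: none
Why: Buffered Dess–Martin oxidation should give the C4 ketone under neutral conditions that tolerate the dithiane and do not epimerise C5.

Step 10
Reactants: 15 1β-[(Z)-3-chlorobut-2-enyl]-2β-(4-methoxybenzyloxy)-1α-methyl-5β-(2-methyl-1,3-dithian-2-yl)cyclopentan-4-one; 16 isopropylmagnesium chloride
Product: 17 1β-[(Z)-3-chlorobut-2-enyl]-4α-isopropyl-2β-(4-methoxybenzyloxy)-1α-methyl-5β-(2-methyl-1,3-dithian-2-yl)cyclopentan-4β-ol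
Conditions: 16, LaCl3·2LiCl, THF, −20 → 0 °C; aq. NH4Cl
Reagents that add atoms: none
Why: Lanthanum-chloride-promoted Grignard 1,2-addition should suppress enolisation and β-hydride reduction, and isopropyl should enter from the α face, anti to the C5 dithianyl group and the C2 ether, giving 4β-OH/4α-isopropyl.

Step 11
Reactants: 17 1β-[(Z)-3-chlorobut-2-enyl]-4α-isopropyl-2β-(4-methoxybenzyloxy)-1α-methyl-5β-(2-methyl-1,3-dithian-2-yl)cyclopentan-4β-ol
Product: 18 1-{1β-[(Z)-3-chlorobut-2-enyl]-4β-hydroxy-4α-isopropyl-2β-(4-methoxybenzyloxy)-1α-methylcyclopent-5β-yl}ethanone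
Conditions: MeI, CaCO3, MeCN/H2O (9:1), 50 °C
Reagents that add atoms: water, O
Why: Alkylative dithiane hydrolysis (S-methylation, then hydrolysis of the sulfonium under carbonate buffering) should unmask the methyl ketone without mercury salts, which could hydrate the vinyl chloride, and without acid or base strong enough for dehydration or retro-aldol cleavage.

Step 12
Reactants: 18 1-{1β-[(Z)-3-chlorobut-2-enyl]-4β-hydroxy-4α-isopropyl-2β-(4-methoxybenzyloxy)-1α-methylcyclopent-5β-yl}ethanone
Product: 19 1-{1β-[(Z)-3-chlorobut-2-enyl]-4α-isopropyl-2β-(4-methoxybenzyloxy)-1α-methyl-4β-(trimethylsilyloxy)cyclopent-5β-yl}ethanone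
Conditions: Me3SiOTf, 2,6-lutidine, CH2Cl2, −78 °C
Reagents that add atoms: trimethylsilyl triflate, C[Si](C)(C)OS(=O)(=O)C(F)(F)F
Why: Silylation of the hindered tertiary alcohol with the silyl triflate and a weak base should protect the aldol hydroxyl against retro-aldol cleavage under the strong base of step 13, while the ketone is not enol-silylated at −78 °C.

Step 13
Reactants: 19 1-{1β-[(Z)-3-chlorobut-2-enyl]-4α-isopropyl-2β-(4-methoxybenzyloxy)-1α-methyl-4β-(trimethylsilyloxy)cyclopent-5β-yl}ethanone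
Product: 21 cis-fused 4α-isopropyl-2β-(4-methoxybenzyloxy)-1α,8-dimethyl-4β-(trimethylsilyloxy)-5α-H-hydroazul-8-en-6-one, via lithium enolate 20 (not isolated)
Conditions: LiN(SiMe3)2 (2.2 equiv), THF, −78 °C; Pd(P(t-Bu)3)2 (10 mol %), THF/toluene (0.01 M), −78 → 50 °C; AcOH, −78 °C
Reagents that add atoms: none
Why: LiN(SiMe3)2 at −78 °C should remove a proton only from the acetyl methyl group (C7), because the other α-hydrogen (C5–H) is tertiary and flanked by the quaternary C1 and the fully substituted C4; zerovalent palladium carrying P(t-Bu)3 then inserts into the vinylic C8–Cl bond with retention of the Z geometry, the enolate replaces chloride on divalent palladium, and C(sp2)–C(sp3) reductive elimination forms C7–C8. The closest known reaction type is the palladium-catalysed α-alkenylation of ketone enolates with vinyl halides, run here intramolecularly. The seven-membered ring closes through an eight-membered palladacycle (palladium bound to C8 and C7), which is within reach because the cis olefin and the cis arrangement of the acetyl group and the butenyl chain hold both carbon termini on the β face; the C8=C9 bond ends up endocyclic. No stereocentre is formed, and C5 keeps its configuration because it is never enolised. The step needs C7 over C5 (C5 attack would close a diquinane) and no β-elimination of the C4 silyloxy group; the pre-formed kinetic enolate secures both, and the second equivalent of base holds the more acidic product as its C7 dienolate until the cold acetic acid quench returns the β,γ-unsaturated ketone.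

Step 14
Reactants: 21 cis-fused 4α-isopropyl-2β-(4-methoxybenzyloxy)-1α,8-dimethyl-4β-(trimethylsilyloxy)-5α-H-hydroazul-8-en-6-one
Product: 22 cis-fused 4β-hydroxy-4α-isopropyl-2β-(4-methoxybenzyloxy)-1α,8-dimethyl-5α-H-hydroazul-8-en-6-one
Conditions: HF·pyridine, pyridine, THF, 0 °C
Reagents that add atoms: none
Why: Buffered fluoride desilylation should remove the tertiary trimethylsilyl ether under conditions too mild to conjugate the β,γ-olefin, to dehydrate the aldol or to cleave the PMB ether.

Step 15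
Reactants: 22 cis-fused 4β-hydroxy-4α-isopropyl-2β-(4-methoxybenzyloxy)-1α,8-dimethyl-5α-H-hydroazul-8-en-6-one
Product: 23 cis-fused 4α-isopropyl-2β-(4-methoxybenzyloxy)-1α,8-dimethyl-5α-H-hydroazul-8-ene-4β,6α-diol
Conditions: Me4NBH(OAc)3, MeCN/AcOH (1:1), −30 → 0 °C
Reagents that add atoms: none
Why: In the Evans–Saksena reduction the C4β-hydroxyl exchanges onto boron and delivers hydride through a six-membered transition state to the β (concave) face of the C6 carbonyl, giving the 1,3-anti 4β,6α-diol, whereas free hydride would be expected to approach the convex α face and give the wrong epimer.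

Step 16
Reactants: 23 cis-fused 4α-isopropyl-2β-(4-methoxybenzyloxy)-1α,8-dimethyl-5α-H-hydroazul-8-ene-4β,6α-diol; 24 3,4,5-trimethoxybenzoyl chloride
Product: 25 6α-(3,4,5-trimethoxybenzoate) of 23
Conditions: 24, Et3N, DMAP (cat.), CH2Cl2, 0 °C → rt
Reagents that add atoms: none
Why: DMAP-catalysed acylation should esterify only the secondary C6 hydroxyl with retention, because the tertiary C4 hydroxyl next to the isopropyl group is too hindered to be acylated.

Step 17
Reactants: 25 6α-(3,4,5-trimethoxybenzoate) of 23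
Product: 26 cis-fused 2β,4β-dihydroxy-4α-isopropyl-1α,8-dimethyl-5α-H-hydroazul-8-en-6α-yl 3,4,5-trimethoxybenzoate
Conditions: DDQ, CH2Cl2/pH 7 buffer (10:1), 0 °C → rt
Reagents that add atoms: none
Why: Oxidative PMB cleavage (hydride abstraction by DDQ, then hydrolysis of the oxocarbenium ion in the wet solvent) should free C2–OH without affecting the aryl ester, the trisubstituted olefin or the tertiary alcohol.

Step 18
Reactants: 26 cis-fused 2β,4β-dihydroxy-4α-isopropyl-1α,8-dimethyl-5α-H-hydroazul-8-en-6α-yl 3,4,5-trimethoxybenzoate; 27 angelic acid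
Product: 29 target CNP0112256.1 (2β-angelate of 26), via mixed anhydride 28 (not isolated)
Conditions: 27, 2,4,6-Cl3C6H2COCl, Et3N, toluene, rt; then 26, 80 °C
Reagents that add atoms: none
Why: Yamaguchi mixed-anhydride esterification without a nucleophilic catalyst should transfer the angeloyl group to the secondary C2 hydroxyl with the Z geometry intact (no reversible conjugate addition that would give the tiglate), while the tertiary C4 hydroxyl stays free.

**Compound list**

1 | (S)-4-(tert-butyldimethylsilyloxy)cyclopent-2-en-1-one | CC(C)(C)[Si](C)(C)O[C@H]1CC(=O)C=C1 | starting material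
2 | (S)-4-(tert-butyldimethylsilyloxy)-2-iodocyclopent-2-en-1-one | CC(C)(C)[Si](C)(C)O[C@H]1CC(=O)C(I)=C1 | intermediate
3 | (S)-8-(tert-butyldimethylsilyloxy)-6-iodo-1,4-dioxaspiro[4.4]non-6-ene | CC(C)(C)[Si](C)(C)O[C@H]1CC2(OCCO2)C(I)=C1 | intermediate
4 | (Z)-1,3-dichlorobut-2-ene | ClC/C=C(/C)Cl | starting material
5 | 6-lithio analogue of 3 (vinyllithium, not isolated) | CC(C)(C)[Si](C)(C)O[C@H]1CC2(OCCO2)C([Li])=C1 | intermediate
6 | (S)-8-(tert-butyldimethylsilyloxy)-6-[(Z)-3-chlorobut-2-enyl]-1,4-dioxaspiro[4.4]non-6-ene | CC(C)(C)[Si](C)(C)O[C@H]1CC2(OCCO2)C(C/C=C(/C)Cl)=C1 | intermediate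
7 | (S)-4-(tert-butyldimethylsilyloxy)-2-[(Z)-3-chlorobut-2-enyl]cyclopent-2-en-1-one | CC(C)(C)[Si](C)(C)O[C@H]1CC(=O)C(C/C=C(/C)Cl)=C1 | intermediate
8 | 2-methyl-1,3-dithiane | CC1SCCCS1 | starting material
9 | 2-lithio-2-methyl-1,3-dithiane (not isolated) | CC1([Li])SCCCS1 | intermediate
10 | lithium C1=C2 enolate of the conjugate adduct, 5β-dithianyl, 4α-OTBS (not isolated) | [Li]OC1=C(C/C=C(/C)Cl)[C@H](C2(C)SCCCS2)[C@@H](O[Si](C)(C)C(C)(C)C)C1 | intermediate
11 | 1β-[(Z)-3-chlorobut-2-enyl]-1α-methyl-5β-(2-methyl-1,3-dithian-2-yl)-4α-(tert-butyldimethylsilyloxy)cyclopentan-2-one | O=C1C[C@H](O[Si](C)(C)C(C)(C)C)[C@@H](C2(C)SCCCS2)[C@@]1(C)C/C=C(/C)Cl | intermediate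
12 | 2β-alcohol from 11 | O[C@H]1C[C@H](O[Si](C)(C)C(C)(C)C)[C@@H](C2(C)SCCCS2)[C@@]1(C)C/C=C(/C)Cl | intermediate
13 | 2β-(4-methoxybenzyl) ether of 12 | COc1ccc(CO[C@H]2C[C@H](O[Si](C)(C)C(C)(C)C)[C@@H](C3(C)SCCCS3)[C@@]2(C)C/C=C(/C)Cl)cc1 | intermediate
14 | 4α-alcohol (TBS removed from 13) | COc1ccc(CO[C@H]2C[C@H](O)[C@@H](C3(C)SCCCS3)[C@@]2(C)C/C=C(/C)Cl)cc1 | intermediate
15 | C4 ketone, 2β-OPMB, 5β-dithianyl | COc1ccc(CO[C@H]2CC(=O)[C@@H](C3(C)SCCCS3)[C@@]2(C)C/C=C(/C)Cl)cc1 | intermediate
16 | isopropylmagnesium chloride | CC(C)[Mg]Cl | starting material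
17 | 4β-hydroxy-4α-isopropyl carbinol, 2β-OPMB, 5β-dithianyl | COc1ccc(CO[C@H]2C[C@](O)(C(C)C)[C@@H](C3(C)SCCCS3)[C@@]2(C)C/C=C(/C)Cl)cc1 | intermediate
18 | 5β-acetyl-4β-hydroxy-4α-isopropyl cyclopentane, 2β-OPMB (β-hydroxy methyl ketone) | COc1ccc(CO[C@H]2C[C@](O)(C(C)C)[C@@H](C(C)=O)[C@@]2(C)C/C=C(/C)Cl)cc1 | intermediate
19 | cyclisation substrate: cis-5β-acetyl-1α-methyl-1β-[(Z)-3-chlorobut-2-enyl]cyclopentane, 2β-OPMB, 4α-isopropyl, 4β-OSiMe3 | COc1ccc(CO[C@H]2C[C@](O[Si](C)(C)C)(C(C)C)[C@@H](C(C)=O)[C@@]2(C)C/C=C(/C)Cl)cc1 | intermediate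
20 | lithium C6=C7 enolate of 19 (not isolated) | COc1ccc(CO[C@H]2C[C@](O[Si](C)(C)C)(C(C)C)[C@@H](C(=C)O[Li])[C@@]2(C)C/C=C(/C)Cl)cc1 | intermediate
21 | cis-hydroazul-8-en-6-one, 2β-OPMB, 4α-isopropyl, 4β-OSiMe3, 1α-CH3, 5α-H | COc1ccc(CO[C@H]2C[C@](O[Si](C)(C)C)(C(C)C)[C@H]3C(=O)CC(C)=CC[C@@]23C)cc1 | intermediate
22 | cis-hydroazul-8-en-6-one, 2β-OPMB, 4β-OH, 4α-isopropyl | COc1ccc(CO[C@H]2C[C@](O)(C(C)C)[C@H]3C(=O)CC(C)=CC[C@@]23C)cc1 | intermediate
23 | cis-hydroazul-8-ene-4β,6α-diol, 2β-OPMB, 4α-isopropyl | COc1ccc(CO[C@H]2C[C@](O)(C(C)C)[C@H]3[C@H](O)CC(C)=CC[C@@]23C)cc1 | intermediate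
24 | 3,4,5-trimethoxybenzoyl chloride | COc1cc(C(=O)Cl)cc(OC)c1OC | starting material
25 | 6α-(3,4,5-trimethoxybenzoate) of 23 | COc1ccc(CO[C@H]2C[C@](O)(C(C)C)[C@H]3[C@H](OC(=O)c4cc(OC)c(OC)c(OC)c4)CC(C)=CC[C@@]23C)cc1 | intermediate
26 | 2β,4β-diol 6α-(3,4,5-trimethoxybenzoate) | O[C@H]1C[C@](O)(C(C)C)[C@H]2[C@H](OC(=O)c3cc(OC)c(OC)c(OC)c3)CC(C)=CC[C@@]12C | intermediate
27 | angelic acid, (Z)-2-methylbut-2-enoic acid | C/C=C(/C)C(=O)O | starting material
28 | angelic 2,4,6-trichlorobenzoic anhydride (not isolated) | C/C=C(/C)C(=O)OC(=O)c1c(Cl)cc(Cl)cc1Cl | intermediate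
29 | CNP0112256.1: 2β-angelate, 6α-(3,4,5-trimethoxybenzoate), 4β-OH, 4α-isopropyl, cis-fused (1R,2S,4S,5R,6R) | C/C=C(/C)C(=O)O[C@H]1C[C@](O)(C(C)C)[C@H]2[C@H](OC(=O)c3cc(OC)c(OC)c(OC)c3)CC(C)=CC[C@@]12C | target

**Step count and risks**

Total step count: 18. Longest linear sequence: 18 steps (1 → 29).

Steps most likely to fail:

1. Step 13. Oxidative addition into the vinylic C–Cl bond may be slower than proton exchange of the lithium enolate, so that enolisation toward C5 (five-membered closure) or β-elimination of the C4 silyloxy group competes with the seven-membered closure. The fallback sets out from 19 and comes back at 21. 19 is converted with LiN(i-Pr)2 and Me3SiCl (THF, −78 °C) into the kinetic trimethylsilyl enol ether F1. F1 is then cyclised without strong base by tin-fluoride-mediated palladium coupling of the enol silane (Pd(P(t-Bu)3)2, Bu3SnF, toluene, 85 °C), in which a regiodefined tin enolate is the nucleophile and the mixture can be heated without enolate equilibration.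

2. Step 5. The hindered tertiary dithianyl anion may add to the carbonyl or remove a C3 proton (followed by loss of silanolate) instead of adding in the conjugate sense to the α-substituted enone, and the tetrasubstituted enolate may exchange protons before methylation. The fallback sets out from 7 and comes back at 18, with a vinyl group as the latent acetyl group. Copper-mediated conjugate addition of CH2=CHMgBr (CuI, Me3SiCl, THF, −78 °C), anti to the C4 silyloxy group, gives the 5β-vinyl trimethylsilyl enol ether F2. MeLi regenerates the lithium enolate, which is methylated (MeI, HMPA) anti to the vinyl group to give the 5β-vinyl ketone F3. The operations of steps 6 to 10 then give in turn the 2β-alcohol F4, its PMB ether F5, the 4α-alcohol F6, the C4 ketone F7 and the 4α-isopropyl carbinol F8, with the same facial arguments (anti to the C5 group). Tsuji–Wacker oxidation of F8 (PdCl2, CuCl, O2, DMF/H2O) converts the vinyl group into the methyl ketone 18; the trisubstituted chloroalkene is inert under these conditions.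

3. Step 10. The isopropyl Grignard reagent may enolise the hindered C4 ketone or reduce it by β-hydride transfer instead of adding to it. The fallback sets out from 15 and comes back at 18. The smaller sp2 nucleophile isopropenylmagnesium bromide with CeCl3 (THF, −78 °C), which cannot transfer a β-hydride in this way, adds from the α face to give the isopropenyl carbinol F9. Dithiane hydrolysis as in step 11 gives the isopropenyl β-hydroxy ketone F10. Hydrogenation with RhCl(PPh3)3 and H2 (benzene, rt) saturates only the 1,1-disubstituted olefin and gives 18.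

**Further compounds**

F1 | step 13 | kinetic trimethylsilyl enol ether of 19 | COc1ccc(CO[C@H]2C[C@](O[Si](C)(C)C)(C(C)C)[C@@H](C(=C)O[Si](C)(C)C)[C@@]2(C)C/C=C(/C)Cl)cc1
F2 | step 5 | 5β-vinyl trimethylsilyl enol ether (C1=C2), 4α-OTBS | C[Si](C)(C)OC1=C(C/C=C(/C)Cl)[C@H](C=C)[C@@H](O[Si](C)(C)C(C)(C)C)C1
F3 | step 5 | 1β-[(Z)-3-chlorobut-2-enyl]-1α-methyl-5β-vinyl-4α-(tert-butyldimethylsilyloxy)cyclopentan-2-one | O=C1C[C@H](O[Si](C)(C)C(C)(C)C)[C@@H](C=C)[C@@]1(C)C/C=C(/C)Cl
F4 | step 5 | 2β-alcohol from F3 | O[C@H]1C[C@H](O[Si](C)(C)C(C)(C)C)[C@@H](C=C)[C@@]1(C)C/C=C(/C)Cl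
F5 | step 5 | 2β-(4-methoxybenzyl) ether of F4 | COc1ccc(CO[C@H]2C[C@H](O[Si](C)(C)C(C)(C)C)[C@@H](C=C)[C@@]2(C)C/C=C(/C)Cl)cc1
F6 | step 5 | 4α-alcohol from F5 | COc1ccc(CO[C@H]2C[C@H](O)[C@@H](C=C)[C@@]2(C)C/C=C(/C)Cl)cc1
F7 | step 5 | C4 ketone from F6 | COc1ccc(CO[C@H]2CC(=O)[C@@H](C=C)[C@@]2(C)C/C=C(/C)Cl)cc1
F8 | step 5 | 4β-hydroxy-4α-isopropyl-5β-vinyl carbinol | COc1ccc(CO[C@H]2C[C@](O)(C(C)C)[C@@H](C=C)[C@@]2(C)C/C=C(/C)Cl)cc1
F9 | step 10 | 4β-hydroxy-4α-isopropenyl carbinol, 5β-dithianyl | COc1ccc(CO[C@H]2C[C@](O)(C(C)=C)[C@@H](C3(C)SCCCS3)[C@@]2(C)C/C=C(/C)Cl)cc1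
F10 | step 10 | 5β-acetyl-4β-hydroxy-4α-isopropenyl cyclopentane | COc1ccc(CO[C@H]2C[C@](O)(C(C)=C)[C@@H](C(C)=O)[C@@]2(C)C/C=C(/C)Cl)cc1
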